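**Plan**

1. Last cut: the O5–CH3 bond, by chelation-controlled demethylation of a 5,7-dimethoxyflavanone. Main cut: C2–C3 and C4–C4a of ring C together, back to an α-aryloxy diazoketone ArO–CH(Ar′)–CO–CHN2 whose carbonyl carbon is the future C4 and whose diazo carbon is the future C3.
2. Further cuts: O1–C2 (Mitsunobu etherification of a mandelate by a phenol) and the bond from ring A to the geranyl chain (ortho-lithiation and allylation).
3. Forward order: the geranyl chain goes onto ring A, ring A is joined to the ring B fragment through O1–C2, ring C is closed last in the key step, and O5 is unmasked at the end.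
4. Stereochemistry: C2 is set as an (S)-carbinol by asymmetric transfer hydrogenation, inverted once in the Mitsunobu step, and then carried unchanged because the 1,2-shift of the Wolff rearrangement goes with retention.
5. Enabling feature: C2 bears O1 and ring B and lies two carbons (C3, C4) from C4a, an arene carbon ortho to O1 and activated by O1, O5 and O7. Ring A of the precursor is symmetric about the axis through C8a and C6, so both ortho carbons are the same and ring closure has one outcome.

Key step: step 8

Assumption: in the transfer hydrogenation of keto ester 7 the aryl group, not the ester, is taken to sit next to the η6-arene of the catalyst, as with aryl alkyl ketones, so the (R,R)-diamine complex should give the (S)-hydroxy ester; if the sense proves opposite, the (S,S)-complex is used and nothing else changes.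

**Route**

Step 1
Reactants: 1 3,5-dimethoxyphenol
Product: 2 (3,5-dimethoxyphenoxy)triisopropylsilane
Conditions: i-Pr3SiCl, imidazole, DMF, 25 °C
Reagents that add atoms: chlorotriisopropylsilane, CC(C)[Si](Cl)(C(C)C)C(C)C
Why: Silyl ether formation should mask the acidic OH with a bulky, non-coordinating group that keeps the base of the next step away from its own ortho positions.

Step 2
Reactants: 2 (3,5-dimethoxyphenoxy)triisopropylsilane; 3 geranyl bromide, (E)-1-bromo-3,7-dimethylocta-2,6-diene
Product: 5 (4-geranyl-3,5-dimethoxyphenoxy)triisopropylsilane, via aryllithium 4 (not isolated)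
Conditions: n-BuLi, TMEDA, THF, 0 → 25 °C; then CuBr·SMe2 (10 mol %), 3, −78 → 0 °C
Reagents that add atoms: none
Why: Directed ortho-metalation should occur at the C–H between the two methoxy groups (doubly coordinated and not shielded by the silyl ether), and copper-catalysed SN2 allylation by the primary allylic bromide should keep the E double bond.

Step 3
Reactants: 5 (4-geranyl-3,5-dimethoxyphenoxy)triisopropylsilane
Product: 6 4-geranyl-3,5-dimethoxyphenol
Conditions: Bu4NF, THF, 0 °C; aqueous NH4Cl work-up
Reagents that add atoms: none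
Why: Fluoride-induced desilylation, driven by the Si–F bond, should free the phenol without touching the two alkenes.

Step 4
Reactants: 7 ethyl 2-(3,4-dimethoxyphenyl)-2-oxoacetate
Product: 8 ethyl (S)-2-(3,4-dimethoxyphenyl)-2-hydroxyacetate
Conditions: RuCl(p-cymene)[(R,R)-TsNCH(Ph)CH(Ph)NH2] (1 mol %), HCO2H/Et3N (5:2), DMF, 25 °C
Reagents that add atoms: none
Why: Noyori–Ikariya asymmetric transfer hydrogenation of an aryl ketone, in which the chiral Ru–H/N–H catalyst delivers hydride to one face of the carbonyl group and so should set the carbinol centre as (S).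

Step 5
Reactants: 6 4-geranyl-3,5-dimethoxyphenol; 8 ethyl (S)-2-(3,4-dimethoxyphenyl)-2-hydroxyacetate
Product: 9 ethyl (R)-2-(3,4-dimethoxyphenyl)-2-(4-geranyl-3,5-dimethoxyphenoxy)acetate
Conditions: PPh3, DIAD, toluene, 0 → 25 °C
Reagents that add atoms: none
Why: Mitsunobu reaction, in which the phenoxide displaces the alkoxyphosphonium group by SN2 with inversion ((S)-alcohol to (R)-ether), the α-ester group disfavouring ionization of the electron-rich benzylic carbon.

Step 6
Reactants: 9 ethyl (R)-2-(3,4-dimethoxyphenyl)-2-(4-geranyl-3,5-dimethoxyphenoxy)acetate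
Product: 10 (R)-2-(3,4-dimethoxyphenyl)-2-(4-geranyl-3,5-dimethoxyphenoxy)acetic acid
Conditions: LiOH·H2O, THF/H2O (3:1), 0 °C; then 1 M HCl to pH 3, 0 °C
Reagents that add atoms: lithium hydroxide, [Li+].[OH-]
Why: Saponification at 0 °C, where acyl cleavage should outrun enolization and the carboxylate formed is no longer enolizable, so the α-centre should be kept.

Step 7
Reactants: 10 (R)-2-(3,4-dimethoxyphenyl)-2-(4-geranyl-3,5-dimethoxyphenoxy)acetic acid
Product: 12 (R)-1-diazo-3-(3,4-dimethoxyphenyl)-3-(4-geranyl-3,5-dimethoxyphenoxy)propan-2-one, via mixed carbonic anhydride 11 (not isolated)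
Conditions: i-BuOCOCl, N-methylmorpholine, THF, −20 °C; then CH2N2, Et2O, −20 → 0 °C
Reagents that add atoms: diazomethane, C=[N+]=[N-]
Why: Acylation of diazomethane by a mixed carbonic anhydride (first stage of an Arndt–Eistert sequence), made cold with a weak tertiary amine so that neither a ketene nor an enol of the activated acid should form and no HCl meets the alkenes.

Step 8
Reactants: 12 (R)-1-diazo-3-(3,4-dimethoxyphenyl)-3-(4-geranyl-3,5-dimethoxyphenoxy)propan-2-one
Product: 15 (S)-2-(3,4-dimethoxyphenyl)-6-geranyl-5,7-dimethoxychroman-4-one, via ketene 13 (not isolated), via acyl trifluoroacetate 14 (not isolated)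
Conditions: hν (365 nm), CH2Cl2 (0.01 M), 4 Å MS, −40 °C; then CF3CO2H (0.3 equiv), −40 → 0 °C
Reagents that add atoms: none
Why: Proposed new method: direct irradiation of the s-Z diazoketone should expel N2 with concerted 1,2-shift of C2 from the carbonyl carbon (the future C4) to the diazo carbon (the future C3), a Wolff rearrangement that forms C2–C3 and gives ketene 13. CF3CO2H, added only after N2 loss because it would protonate the diazoketone, should add to the ketene to give mixed anhydride 14, whose acyl carbon C4 is attacked by C4a of ring A (intramolecular Friedel–Crafts acylation, 6-exo-trig closure of ring C), which forms C4–C4a and returns the acid. The closest known reactions are the Arndt–Eistert homologation, where the same ketene is taken up by a heteroatom nucleophile, and the mixed-anhydride cyclization of 3-aryloxypropanoic acids to chroman-4-ones; new is only the capture of the Wolff ketene by an arene carbon in the same flask. No stereocentre is created: C2 migrates with retention, so (R)-12 should give (S)-15, the descriptor changing only because the priorities change. Rearrangement must outrun carbene attack on ring A, which metal-free photolysis at low temperature should secure, and ring closure must outrun ionization of the C2–O1 bond, which the short path to the triply activated C4a and the low acid concentration should secure. Regiocontrol is not needed, because ring A is symmetric about the axis through C8a and C6 and attack at either ortho carbon gives the same 5,7-dimethoxy compound.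

Step 9
Reactants: 15 (S)-2-(3,4-dimethoxyphenyl)-6-geranyl-5,7-dimethoxychroman-4-one
Product: 16 (S)-2-(3,4-dimethoxyphenyl)-6-geranyl-5-hydroxy-7-methoxychroman-4-one
Conditions: BCl3 (1.2 equiv), CH2Cl2, −78 °C; cold aqueous NaHCO3 quench
Reagents that add atoms: none
Why: Chelation-controlled ether cleavage, in which boron bound between the C4 carbonyl oxygen and the peri O5 lets chloride remove only that methyl group, at a temperature and in an aprotic medium where the other three methyl ethers, the alkenes and the C2–O1 bond should be left alone.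

**Compound list**

1 | 3,5-dimethoxyphenol | COc1cc(O)cc(OC)c1 | starting material
2 | (3,5-dimethoxyphenoxy)triisopropylsilane | COc1cc(O[Si](C(C)C)(C(C)C)C(C)C)cc(OC)c1 | intermediate
3 | geranyl bromide, (E)-1-bromo-3,7-dimethylocta-2,6-diene | BrC/C=C(\C)CCC=C(C)C | starting material
4 | [2,6-dimethoxy-4-(triisopropylsilyloxy)phenyl]lithium | [Li]c1c(OC)cc(O[Si](C(C)C)(C(C)C)C(C)C)cc1OC | intermediate
5 | (4-geranyl-3,5-dimethoxyphenoxy)triisopropylsilane [geranyl = (2E)-3,7-dimethylocta-2,6-dien-1-yl] | COc1cc(O[Si](C(C)C)(C(C)C)C(C)C)cc(OC)c1C/C=C(\C)CCC=C(C)C | intermediate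
6 | 4-geranyl-3,5-dimethoxyphenol | COc1cc(O)cc(OC)c1C/C=C(\C)CCC=C(C)C | intermediate
7 | ethyl 2-(3,4-dimethoxyphenyl)-2-oxoacetate | CCOC(=O)C(=O)c1ccc(OC)c(OC)c1 | starting material
8 | ethyl (S)-2-(3,4-dimethoxyphenyl)-2-hydroxyacetate | CCOC(=O)[C@@H](O)c1ccc(OC)c(OC)c1 | intermediate
9 | ethyl (R)-2-(3,4-dimethoxyphenyl)-2-(4-geranyl-3,5-dimethoxyphenoxy)acetate | CCOC(=O)[C@H](Oc1cc(OC)c(C/C=C(\C)CCC=C(C)C)c(OC)c1)c1ccc(OC)c(OC)c1 | intermediate
10 | (R)-2-(3,4-dimethoxyphenyl)-2-(4-geranyl-3,5-dimethoxyphenoxy)acetic acid | OC(=O)[C@H](Oc1cc(OC)c(C/C=C(\C)CCC=C(C)C)c(OC)c1)c1ccc(OC)c(OC)c1 | intermediate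
11 | isobutyl carbonic anhydride of acid 10 | CC(C)COC(=O)OC(=O)[C@H](Oc1cc(OC)c(C/C=C(\C)CCC=C(C)C)c(OC)c1)c1ccc(OC)c(OC)c1 | intermediate
12 | (R)-1-diazo-3-(3,4-dimethoxyphenyl)-3-(4-geranyl-3,5-dimethoxyphenoxy)propan-2-one | [N-]=[N+]=CC(=O)[C@H](Oc1cc(OC)c(C/C=C(\C)CCC=C(C)C)c(OC)c1)c1ccc(OC)c(OC)c1 | intermediate
13 | (S)-3-(3,4-dimethoxyphenyl)-3-(4-geranyl-3,5-dimethoxyphenoxy)prop-1-en-1-one (ketene) | O=C=C[C@H](Oc1cc(OC)c(C/C=C(\C)CCC=C(C)C)c(OC)c1)c1ccc(OC)c(OC)c1 | intermediate
14 | (S)-3-(3,4-dimethoxyphenyl)-3-(4-geranyl-3,5-dimethoxyphenoxy)propanoic trifluoroacetic anhydride | O=C(C[C@H](Oc1cc(OC)c(C/C=C(\C)CCC=C(C)C)c(OC)c1)c1ccc(OC)c(OC)c1)OC(=O)C(F)(F)F | intermediate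
15 | (S)-2-(3,4-dimethoxyphenyl)-6-geranyl-5,7-dimethoxychroman-4-one | COc1ccc([C@@H]2CC(=O)c3c(OC)c(C/C=C(\C)CCC=C(C)C)c(OC)cc3O2)cc1OC | intermediate
16 | (S)-2-(3,4-dimethoxyphenyl)-6-geranyl-5-hydroxy-7-methoxychroman-4-one | COc1ccc([C@@H]2CC(=O)c3c(cc(OC)c(C/C=C(\C)CCC=C(C)C)c3O)O2)cc1OC | target

**Count**

Total steps: 9. Longest linear sequence: 8 steps (1, 2, 3, 5, 6, 7, 8, 9).

**Steps most likely to fail**

Step 8 (Proposed new method). The ketene may be lost to dimerization or hydration before the arene attacks, or the acid may ionize the C2–O1 bond ahead of ring closure, with elimination of the phenol or loss of configuration. The fallback separates the two bond formations with known chemistry and sets out from diazoketone 12. Irradiation at 365 nm in THF/H2O should give, by Wolff rearrangement and hydration of the ketene (Arndt–Eistert homologation, retention at C2), (S)-3-(3,4-dimethoxyphenyl)-3-(4-geranyl-3,5-dimethoxyphenoxy)propanoic acid F1. (CF3CO)2O in CH2Cl2 at 0 °C should then close ring C through mixed anhydride 14 by the established Friedel–Crafts cyclization of 3-aryloxypropanoic acids, which comes back to the route at 15.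

Step 5. The alkoxyphosphonium intermediate may ionize in part at the electron-rich benzylic carbon, which erodes the enantiomeric purity, or the electron-rich phenol may be alkylated on carbon. The fallback makes the C2–O1 bond by enantioselective carbene insertion into the O–H bond instead of by substitution, and sets out from keto ester 7 and phenol 6. Condensation of 7 with TsNHNH2 (EtOH, 60 °C) should give ethyl 2-(3,4-dimethoxyphenyl)-2-(tosylhydrazono)acetate F2. DBU in CH2Cl2 should convert it by Bamford–Stevens elimination into ethyl 2-diazo-2-(3,4-dimethoxyphenyl)acetate F3. Insertion of the carbene from F3 into the O–H bond of 6 with PdCl2(PhCN)2, a chiral spiro bis(oxazoline) ligand and Na[B(C6H3(CF3)2)4] in CHCl3 should give ester 9 directly, the ligand antipode being chosen that gives the (R)-ether. The fallback comes back to the route at 9.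

Step 2. Metalation may occur next to the silyl ether instead of between the methoxy groups, followed by migration of silicon from oxygen to carbon. The fallback puts the oxygen on ring A after the geranyl chain, and sets out from geranyl bromide 3 and commercial 1,3-dimethoxybenzene (COc1cccc(OC)c1). Lithiation with n-BuLi in THF can only give (2,6-dimethoxyphenyl)lithium F4, and copper-catalysed allylation with 3 should give 2-geranyl-1,3-dimethoxybenzene F5. Sterically governed C–H borylation ([Ir(OMe)(cod)]2, 4,4′-di-tert-butyl-2,2′-bipyridine, B2pin2, THF, 60 °C) at the only ring C–H without an ortho substituent should give 2-(4-geranyl-3,5-dimethoxyphenyl)-4,4,5,5-tetramethyl-1,3,2-dioxaborolane F6. Oxidation with NaBO3·4H2O in THF/H2O, which does not epoxidize the alkenes, should give phenol 6, where the fallback comes back to the route.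

**Further compounds**

F1 | step 8 | (S)-3-(3,4-dimethoxyphenyl)-3-(4-geranyl-3,5-dimethoxyphenoxy)propanoic acid | OC(=O)C[C@H](Oc1cc(OC)c(C/C=C(\C)CCC=C(C)C)c(OC)c1)c1ccc(OC)c(OC)c1
F2 | step 5 | ethyl 2-(3,4-dimethoxyphenyl)-2-(tosylhydrazono)acetate | CCOC(=O)C(=NNS(=O)(=O)c1ccc(C)cc1)c1ccc(OC)c(OC)c1
F3 | step 5 | ethyl 2-diazo-2-(3,4-dimethoxyphenyl)acetate | CCOC(=O)C(=[N+]=[N-])c1ccc(OC)c(OC)c1
F4 | step 2 | (2,6-dimethoxyphenyl)lithium | [Li]c1c(OC)cccc1OC
F5 | step 2 | 2-geranyl-1,3-dimethoxybenzene | COc1cccc(OC)c1C/C=C(\C)CCC=C(C)C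
F6 | step 2 | 2-(4-geranyl-3,5-dimethoxyphenyl)-4,4,5,5-tetramethyl-1,3,2-dioxaborolane | COc1cc(B2OC(C)(C)C(C)(C)O2)cc(OC)c1C/C=C(\C)CCC=C(C)C
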